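**Plan**

Locants are those of the chromene core (O1, C2–C4, C4a, C5–C8, C8a). Retrosynthetic cuts, in order: C8–prenyl; O1–C2 and the C4 acyl unit on C4a; then C7–C8 and C4a–C8a together; then the cyclobutenone (ketene + ynol ether) and the siloxyalkyne (ester homologation).
Enabling feature: the carbocycle C4a–C5–C6–C7–C8–C8a is a disguised phloroglucinol whose oxygenated carbons C5, C7, C8a alternate with the carbon-substituted C4a, C6, C8. C7(=O)–C6–C5(O)–C4a therefore maps onto a 3-alkoxy vinylketene and C8–C8a(O) onto a 1-siloxyalkyne of matching polarity.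
Forward order of rings: the benzene ring first, by convergent thermal benzannulation of two chiral fragments that delivers three differentiated oxygens; then the dihydropyranone (formylation, hydroacylation, oxa-Michael); last, dearomatization at C8 and deprotection.
Stereochemistry: the cyclobutane comes from (+)-α-pinene, all ten carbons kept (its C3 becomes C8a). C3 of the hexanoic acid comes from desymmetrization of 3-propylglutaric anhydride. The cis C2/C3 pair comes from a quinine-mediated oxa-Michael addition. C8 comes from ligand-controlled palladium allylation.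

Key step: step 8

Remark: the absolute sense of the reagent-controlled steps 12 (quinine) and 13 ((R,R)-ligand) is assigned by analogy with the closest substrates; if a sense proves opposite, the pseudoenantiomeric alkaloid or the antipodal ligand is used instead. The alkaloid in step 6 is chosen to deliver (R)-13.

**Route**

Step 1
Reactants: 1 (+)-α-pinene
Product: 2 cis-pinonic acid
Conditions: RuCl3·xH2O (cat.), NaIO4, CCl4/MeCN/H2O, rt
Reagents that add atoms: sodium periodate [Na+].[O-]I(=O)(=O)=O; water O
Why: RuO4 formed in situ cleaves the trisubstituted alkene oxidatively to methyl ketone and carboxylic acid without touching the two ring stereocenters, so the cis-1,3-disubstituted cyclobutane of the target is taken intact from the terpene.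

Step 2
Reactants: 2 cis-pinonic acid
Product: 3 methyl cis-pinonate
Conditions: MeI, K2CO3, DMF, rt
Reagents that add atoms: iodomethane CI
Why: SN2 O-alkylation of the carboxylate under weakly basic conditions gives the ester needed for the homologation without epimerizing the carbon next to the ketone.

Step 3
Reactants: 3 methyl cis-pinonate
Product: 4 isopropenyl ester
Conditions: Ph3PCH3Br, KOtBu, THF, 0 °C → rt
Reagents that add atoms: methyltriphenylphosphonium bromide C[P+](c1ccccc1)(c1ccccc1)c1ccccc1.[Br-]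
Why: Wittig methylenation of the methyl ketone with the preformed ylide installs the isopropenyl group chemoselectively over the ester, and short contact at low temperature should preserve the ring stereocenter next to the ketone.

Step 4
Reactants: 4 isopropenyl ester
Product: 6 siloxyalkyne, via lithium ynolate 5 (not isolated)
Conditions: CH2Br2, LiTMP (lithium 2,2,6,6-tetramethylpiperidide), THF, −78 °C; n-BuLi, −78 → 0 °C; iPr3SiCl, −78 °C → rt
Reagents that add atoms: dibromomethane BrCBr; chlorotri(propan-2-yl)silane CC(C)[Si](Cl)(C(C)C)C(C)C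
Why: Kowalski ester homologation: dibromomethyllithium adds to the ester, bromine–lithium exchange on the dibromo enolate triggers 1,2-shift of the cyclobutylmethyl group to the carbenoid carbon to give ynolate 5 (the former ester carbon keeps its oxygen and becomes C8a), and the bulky silyl chloride traps 5 on oxygen.

Step 5
Reactants: 7 2-(trimethylsilyl)ethanol, 8 trichloroethene
Product: 11 ynol ether, via dichlorovinyl ether 9 (not isolated), via lithium alkoxyacetylide 10 (not isolated)
Conditions: KH, THF, 0 °C; 8, −50 °C → rt; n-BuLi (2.2 equiv), −78 → −40 °C; H2O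
Reagents that add atoms: none
Why: The potassium alkoxide (kept cold to avoid Peterson-type loss of ethene) adds to dichloroacetylene formed in situ from 8 to give the (E)-dichlorovinyl ether 9, which n-BuLi converts by elimination and chlorine–lithium exchange into acetylide 10, protonated to the terminal alkynyl ether (established alcohol-to-ynol-ether sequence).

Step 6
Reactants: 12 3-propylglutaric anhydride
Product: 13 (R)-hemiester
Conditions: quinidine or quinine (1.1 equiv, using the one that gives the (R)-hemiester), MeOH (3 equiv), toluene, −55 °C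
Reagents that add atoms: methanol CO
Why: Alkaloid-mediated methanolysis selects one of the two enantiotopic carbonyl groups of the prochiral anhydride (desymmetrization) and so sets the propyl-bearing stereocenter as (R) in 13, which corresponds to (S) at C3 of the hexanoic acid chain of the target.

Step 7
Reactants: 13 (R)-hemiester, 11 ynol ether
Product: 16 cyclobutenone, via acid chloride 14 (not isolated), via ketene 15 (not isolated)
Conditions: (COCl)2, DMF (cat.), CH2Cl2, 0 °C → rt; evaporate; 11 (1.5 equiv), Et3N, MeCN, 0 °C → rt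
Reagents that add atoms: none
Why: Oxalyl chloride gives 14, triethylamine dehydrochlorinates it to aldoketene 15, and a regioselective ketene–ynol ether [2+2] cycloaddition (terminal alkyne carbon to the ketene carbonyl carbon) gives the 3-alkoxy-4-alkylcyclobutenone; its new ring stereocenter forms unselectively and is erased in step 8.

Step 8
Reactants: 16 cyclobutenone, 6 siloxyalkyne
Product: 21 phenol, via vinylketene 17 (not isolated), via alkenylcyclobutenone 18 (not isolated), via dienylketene 19 (not isolated), via cyclohexadienone 20 (not isolated)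
Conditions: 6 (1.3 equiv), toluene, 80 °C then 110 °C, sealed tube, argon
Reagents that add atoms: none
Why: Heat opens 16 by 4π-electrocyclic cleavage of its C(=O)–C(sp3) bond to the 3-alkoxy vinylketene 17, whose ketene C=C adds 6 in a regiospecific [2+2] (ketene carbonyl carbon to the nucleophilic alkyl-bearing alkyne carbon = C7–C8, ketene α-carbon to the siloxy-bearing carbon = C4a–C8a) to give 18; a second 4π opening gives 19, 6π-electrocyclization (C6–C7) gives 20, and tautomerization gives 21. The closest known reaction type is the Danheiser benzannulation of cyclobutenones with alkoxy- or siloxyalkynes. One ring is closed, the benzene ring, by a pericyclic relay ([2+2], 4π opening, 6π-electrocyclic closure) that amounts to a [4+2] union of the C7–C6–C5–C4a unit with the C8–C8a unit; the pyranone ring is not yet present. No stereocenter is created, since the sp3 ring carbons of 16, 18 and 20 all become aromatic, and the cyclobutane and side-chain centers lie outside the reacting π-system and should not epimerize under neutral thermolysis. The selectivities needed are the orientation of the [2+2], secured by the polarization of the ynol ether and of the ketene, and suppression of ketene capture by the product phenol, secured by slow thermal generation of 17 in the presence of excess 6; the hexasubstituted arene arrives with its three oxygens differentiated (free OH at C7, silyl ether at C8a, alkyl ether at C5).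

Step 9
Reactants: 21 phenol
Product: 22 diol
Conditions: TBAF, AcOH, THF, 0 °C
Reagents that add atoms: none
Why: Buffered fluoride cleaves the aryl silyl ether selectively (Si–F bond formation) and frees the hydroxyl that will become O1, while the 2-(trimethylsilyl)ethyl ether, which needs forcing fluoride conditions, and the ester should survive.

Step 10
Reactants: 22 diol
Product: 23 salicylaldehyde
Conditions: MgCl2, Et3N, (CH2O)n, MeCN, 70 °C; 1 M HCl work-up
Reagents that add atoms: paraformaldehyde (as formaldehyde) C=O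
Why: Magnesium-mediated ortho-formylation: the magnesium phenoxide binds formaldehyde and delivers it to the adjacent ring carbon while a second formaldehyde accepts hydride, so the aldehyde should enter only at the single unsubstituted carbon (future C4a), ortho to the newly freed hydroxyl.

Step 11
Reactants: 23 salicylaldehyde
Product: 24 hydroxyaryl enone
Conditions: [RhCl(cod)]2 (2.5 mol%), 1,1'-bis(diphenylphosphino)ferrocene (5 mol%), Na2CO3 (5 mol%), but-2-yne (5 equiv), toluene, 80 °C, sealed tube
Reagents that add atoms: but-2-yne CC#CC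
Why: Hydroxyl-directed aldehyde C–H activation by rhodium, syn insertion of the alkyne and reductive elimination (intermolecular alkyne hydroacylation of a salicylaldehyde) should give the (E)-2-methylbut-2-enoyl ketone.

Step 12
Reactants: 24 hydroxyaryl enone
Product: 25 cis-chromanone
Conditions: quinine (20 mol%), chlorobenzene, rt
Reagents that add atoms: none
Why: Intramolecular oxa-Michael addition within a chiral phenoxide–quininium ion pair should set C2 as (R) by face-selective C–O bond formation, and kinetic protonation of the resulting enol anti to the new C2 methyl group should set C3 as (S), i.e. the cis pair; the weak base at room temperature avoids equilibration to the trans isomer.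

Step 13
Reactants: 25 cis-chromanone
Product: 26 dearomatized prenyl dienone
Conditions: Pd2(dba)3·CHCl3 (2.5 mol%), (1R,2R)-N,N'-bis[2-(diphenylphosphino)benzoyl]cyclohexane-1,2-diamine (7.5 mol%), methyl 3-methylbut-2-en-1-yl carbonate (1.5 equiv), toluene, 0 °C → rt
Reagents that add atoms: methyl 3-methylbut-2-en-1-yl carbonate COC(=O)OCC=C(C)C
Why: Tsuji–Trost allylic dearomatization: zerovalent palladium ionizes the carbonate to a π-prenyl complex and methoxide (after loss of CO2), the C7 phenoxide attacks through carbon at the unsubstituted allyl terminus (O-allylation being reversible under the catalyst), C8 with its primary alkyl group should be preferred over C6 with its branched chain, and the chiral diphosphine pocket is relied on to select the face of the planar phenoxide so that C8 forms as (R); the product has no acidic OH and cannot be allylated twice.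

Step 14
Reactants: 26 dearomatized prenyl dienone
Product: 28 target acid, via methyl ester 27 (not isolated)
Conditions: TBAF, THF, rt; then LiOH, THF/H2O, rt; 1 M HCl, 0 °C
Reagents that add atoms: lithium hydroxide [Li+].[OH-]
Why: Fluoride attacks silicon and fragments the vinylogous 2-(trimethylsilyl)ethyl ester (loss of ethene) to the C5 enolate of 27, and hydroxide then saponifies the methyl ester while the delocalized anion shields the C8 β-dicarbonyl array from retro-Claisen cleavage and C3 from epimerization; cold acidification gives 28.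

**Compound list**

1 | (+)-α-pinene, (1R,5R)-2,6,6-trimethylbicyclo[3.1.1]hept-2-ene | CC1=CC[C@@H]2C[C@H]1C2(C)C | starting material
2 | cis-pinonic acid, 2-[(1S,3S)-3-acetyl-2,2-dimethylcyclobutyl]acetic acid | CC(=O)[C@H]1C[C@@H](CC(=O)O)C1(C)C | intermediate
3 | methyl 2-[(1S,3S)-3-acetyl-2,2-dimethylcyclobutyl]acetate | CC(=O)[C@H]1C[C@@H](CC(=O)OC)C1(C)C | intermediate
4 | methyl 2-[(1S,3R)-2,2-dimethyl-3-(prop-1-en-2-yl)cyclobutyl]acetate | C=C(C)[C@H]1C[C@@H](CC(=O)OC)C1(C)C | intermediate
5 | lithium 3-[(1S,3R)-2,2-dimethyl-3-(prop-1-en-2-yl)cyclobutyl]prop-1-yn-1-olate | C=C(C)[C@H]1C[C@@H](CC#C[O-])C1(C)C.[Li+] | intermediate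
6 | ({3-[(1S,3R)-2,2-dimethyl-3-(prop-1-en-2-yl)cyclobutyl]prop-1-yn-1-yl}oxy)tri(propan-2-yl)silane | C=C(C)[C@H]1C[C@@H](CC#CO[Si](C(C)C)(C(C)C)C(C)C)C1(C)C | intermediate
7 | 2-(trimethylsilyl)ethanol | C[Si](C)(C)CCO | starting material
8 | trichloroethene | ClC=C(Cl)Cl | starting material
9 | {2-[(E)-(1,2-dichloroethenyl)oxy]ethyl}trimethylsilane | C[Si](C)(C)CCO/C(Cl)=C\Cl | intermediate
10 | lithium [2-(trimethylsilyl)ethoxy]ethynide | C[Si](C)(C)CCOC#[C-].[Li+] | intermediate
11 | [2-(ethynyloxy)ethyl]trimethylsilane | C[Si](C)(C)CCOC#C | intermediate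
12 | 3-propylglutaric anhydride, 4-propyloxane-2,6-dione | CCCC1CC(=O)OC(=O)C1 | starting material
13 | (3R)-3-(2-methoxy-2-oxoethyl)hexanoic acid | OC(=O)C[C@@H](CCC)CC(=O)OC | intermediate
14 | methyl (3S)-3-(2-chloro-2-oxoethyl)hexanoate | ClC(=O)C[C@@H](CCC)CC(=O)OC | intermediate
15 | methyl (3S)-3-(2-oxoethenyl)hexanoate (ketene) | O=C=C[C@@H](CCC)CC(=O)OC | intermediate
16 | methyl (3S)-3-{2-oxo-4-[2-(trimethylsilyl)ethoxy]cyclobut-3-en-1-yl}hexanoate, both epimers at the ring carbon | O=C1C=C(OCC[Si](C)(C)C)C1[C@@H](CCC)CC(=O)OC | intermediate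
17 | methyl (3S,4Z)-7-oxo-3-propyl-5-[2-(trimethylsilyl)ethoxy]hepta-4,6-dienoate (vinylketene) | O=C=C/C(OCC[Si](C)(C)C)=C/[C@@H](CCC)CC(=O)OC | intermediate
18 | methyl (3S,4Z)-5-(3-{[(1S,3R)-2,2-dimethyl-3-(prop-1-en-2-yl)cyclobutyl]methyl}-4-oxo-2-{[tri(propan-2-yl)silyl]oxy}cyclobut-2-en-1-yl)-3-propyl-5-[2-(trimethylsilyl)ethoxy]pent-4-enoate, both ring epimers | C=C(C)[C@H]1C[C@@H](CC2=C(O[Si](C(C)C)(C(C)C)C(C)C)C(/C(OCC[Si](C)(C)C)=C/[C@@H](CCC)CC(=O)OC)C2=O)C1(C)C | intermediate
19 | methyl (3S,4Z,6E)-8-{[(1S,3R)-2,2-dimethyl-3-(prop-1-en-2-yl)cyclobutyl]methyl}-9-oxo-3-propyl-7-{[tri(propan-2-yl)silyl]oxy}-5-[2-(trimethylsilyl)ethoxy]nona-4,6,8-trienoate (dienylketene) | C=C(C)[C@H]1C[C@@H](CC(=C=O)/C(O[Si](C(C)C)(C(C)C)C(C)C)=C\C(OCC[Si](C)(C)C)=C\[C@@H](CCC)CC(=O)OC)C1(C)C | intermediate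
20 | methyl (3S)-3-(3-{[(1S,3R)-2,2-dimethyl-3-(prop-1-en-2-yl)cyclobutyl]methyl}-2-oxo-4-{[tri(propan-2-yl)silyl]oxy}-6-[2-(trimethylsilyl)ethoxy]cyclohexa-3,5-dien-1-yl)hexanoate, both ring epimers | C=C(C)[C@H]1C[C@@H](CC2=C(O[Si](C(C)C)(C(C)C)C(C)C)C=C(OCC[Si](C)(C)C)C([C@@H](CCC)CC(=O)OC)C2=O)C1(C)C | intermediate
21 | methyl (3S)-3-[3-{[(1S,3R)-2,2-dimethyl-3-(prop-1-en-2-yl)cyclobutyl]methyl}-2-hydroxy-4-{[tri(propan-2-yl)silyl]oxy}-6-[2-(trimethylsilyl)ethoxy]phenyl]hexanoate | C=C(C)[C@H]1C[C@@H](Cc2c(O)c([C@@H](CCC)CC(=O)OC)c(OCC[Si](C)(C)C)cc2O[Si](C(C)C)(C(C)C)C(C)C)C1(C)C | intermediate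
22 | methyl (3S)-3-[3-{[(1S,3R)-2,2-dimethyl-3-(prop-1-en-2-yl)cyclobutyl]methyl}-2,4-dihydroxy-6-[2-(trimethylsilyl)ethoxy]phenyl]hexanoate | C=C(C)[C@H]1C[C@@H](Cc2c(O)c([C@@H](CCC)CC(=O)OC)c(OCC[Si](C)(C)C)cc2O)C1(C)C | intermediate
23 | methyl (3S)-3-[3-{[(1S,3R)-2,2-dimethyl-3-(prop-1-en-2-yl)cyclobutyl]methyl}-5-formyl-2,4-dihydroxy-6-[2-(trimethylsilyl)ethoxy]phenyl]hexanoate | C=C(C)[C@H]1C[C@@H](Cc2c(O)c([C@@H](CCC)CC(=O)OC)c(OCC[Si](C)(C)C)c(C=O)c2O)C1(C)C | intermediate
24 | methyl (3S)-3-[3-{[(1S,3R)-2,2-dimethyl-3-(prop-1-en-2-yl)cyclobutyl]methyl}-2,4-dihydroxy-5-[(2E)-2-methylbut-2-enoyl]-6-[2-(trimethylsilyl)ethoxy]phenyl]hexanoate | C=C(C)[C@H]1C[C@@H](Cc2c(O)c([C@@H](CCC)CC(=O)OC)c(OCC[Si](C)(C)C)c(C(=O)/C(C)=C/C)c2O)C1(C)C | intermediate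
25 | methyl (3S)-3-[(2R,3S)-8-{[(1S,3R)-2,2-dimethyl-3-(prop-1-en-2-yl)cyclobutyl]methyl}-7-hydroxy-2,3-dimethyl-4-oxo-5-[2-(trimethylsilyl)ethoxy]-3,4-dihydro-2H-chromen-6-yl]hexanoate | C=C(C)[C@H]1C[C@@H](Cc2c(O)c([C@@H](CCC)CC(=O)OC)c(OCC[Si](C)(C)C)c3c2O[C@H](C)[C@H](C)C3=O)C1(C)C | intermediate
26 | methyl (3S)-3-[(2R,3S,8R)-8-{[(1S,3R)-2,2-dimethyl-3-(prop-1-en-2-yl)cyclobutyl]methyl}-2,3-dimethyl-8-(3-methylbut-2-en-1-yl)-4,7-dioxo-5-[2-(trimethylsilyl)ethoxy]-3,4,7,8-tetrahydro-2H-chromen-6-yl]hexanoate | C=C(C)[C@H]1C[C@@H](C[C@@]2(CC=C(C)C)C(=O)C([C@@H](CCC)CC(=O)OC)=C(OCC[Si](C)(C)C)C3=C2O[C@H](C)[C@H](C)C3=O)C1(C)C | intermediate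
27 | methyl (3S)-3-[(2R,3S,8R)-8-{[(1S,3R)-2,2-dimethyl-3-(prop-1-en-2-yl)cyclobutyl]methyl}-5-hydroxy-2,3-dimethyl-8-(3-methylbut-2-en-1-yl)-4,7-dioxo-3,4,7,8-tetrahydro-2H-chromen-6-yl]hexanoate (formed as its enolate) | C=C(C)[C@H]1C[C@@H](C[C@@]2(CC=C(C)C)C(=O)C([C@@H](CCC)CC(=O)OC)=C(O)C3=C2O[C@H](C)[C@H](C)C3=O)C1(C)C | intermediate
28 | (3S)-3-[(2R,3S,8R)-8-{[(1S,3R)-2,2-dimethyl-3-(prop-1-en-2-yl)cyclobutyl]methyl}-5-hydroxy-2,3-dimethyl-8-(3-methylbut-2-en-1-yl)-4,7-dioxo-3,4,7,8-tetrahydro-2H-chromen-6-yl]hexanoic acid | C=C(C)[C@H]1C[C@@H](C[C@@]2(CC=C(C)C)C(=O)C([C@@H](CCC)CC(=O)O)=C(O)C3=C2O[C@H](C)[C@H](C)C3=O)C1(C)C | target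

**Count**

Total steps: 14. Longest linear sequence: 11 steps (steps 1–4, then 8–14).

**Steps most likely to fail**

1. Step 13. What may go wrong: poor facial discrimination at C8 by the catalyst in a substrate that already carries six stereocenters, attack through C6 instead of C8, or O-allylation that does not revert. Prior closure of the hydroxy ester 25 to its dihydrocoumarin lactone would not matter, because methoxide released from the carbonate would reopen it.
Fallback, from 25 back to 28: a substrate-controlled sigmatropic relay in place of catalyst control. 25 is acylated at the C7 hydroxyl (pivaloyl chloride, Et3N, DMAP) to the C7 pivalate F1. Fluoride (TBAF, THF, rt to 50 °C) removes the 2-(trimethylsilyl)ethyl group to give the chelated C5 phenol F2. Mitsunobu etherification with 3-methylbut-2-en-1-ol (PPh3, DIAD) gives the C5 prenyl ether F3. Heating (toluene, 120 °C) induces a para-Claisen rearrangement, a [3,3] shift to C4a followed by a Cope shift to C8, which can end only at C8 (para to O5), and gives the 8-prenyl dienone enol pivalate F4. The first shift should occur on the face of C4a opposite the axial C3 methyl group of the cis-chromanone, and the suprafacial Cope shift carries the prenyl group to the same face of C8, which is the (8R) configuration. LiOH then cleaves the enol pivalate and the methyl ester of F4 to give 28.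

2. Step 8. What may go wrong: slow electrocyclic opening of the donor-stabilized cyclobutenone, so that thermal loss of the siloxyalkyne and acylation of the product phenol by the ketene outrun the annulation.
Fallback, from 13 back to 21: the vinylketene is generated at room temperature by elimination instead of by ring opening. 13 is homologated (carbonyldiimidazole, then the magnesium salt of mono-tert-butyl malonate) to the β-keto ester F5. Mitsunobu O-alkylation of its enol with 2-(trimethylsilyl)ethanol gives the (E)-enol ether F6. SOCl2 converts the tert-butyl ester directly into the acid chloride F7. Et3N at room temperature in the presence of 6 effects 1,4-dehydrochlorination to vinylketene 17, which is trapped as 18; brief heating completes the sequence through 19 and 20 to 21.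

3. Step 11. What may go wrong: sluggish C–H activation at the doubly ortho-substituted aldehyde, decarbonylation, or base-induced premature ring closure of the hydroxy enone, which would bypass the stereocontrol of step 12.
Fallback, from 23 back to 24: polar two-step acylation instead of C–H activation. Nozaki–Hiyama–Kishi addition of (E)-2-iodobut-2-ene (CrCl2, NiCl2 cat., DMF), chemoselective for the aldehyde over the ester, gives the allylic alcohol F8 as a mixture of carbinol epimers. MnO2 then oxidizes the benzylic allylic alcohol to ketone 24.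

**Further compounds**

F1 | step 13 | methyl (3S)-3-[(2R,3S)-8-{[(1S,3R)-2,2-dimethyl-3-(prop-1-en-2-yl)cyclobutyl]methyl}-7-(2,2-dimethylpropanoyloxy)-2,3-dimethyl-4-oxo-5-[2-(trimethylsilyl)ethoxy]-3,4-dihydro-2H-chromen-6-yl]hexanoate | C=C(C)[C@H]1C[C@@H](Cc2c(OC(=O)C(C)(C)C)c([C@@H](CCC)CC(=O)OC)c(OCC[Si](C)(C)C)c3c2O[C@H](C)[C@H](C)C3=O)C1(C)C
F2 | step 13 | methyl (3S)-3-[(2R,3S)-8-{[(1S,3R)-2,2-dimethyl-3-(prop-1-en-2-yl)cyclobutyl]methyl}-7-(2,2-dimethylpropanoyloxy)-5-hydroxy-2,3-dimethyl-4-oxo-3,4-dihydro-2H-chromen-6-yl]hexanoate | C=C(C)[C@H]1C[C@@H](Cc2c(OC(=O)C(C)(C)C)c([C@@H](CCC)CC(=O)OC)c(O)c3c2O[C@H](C)[C@H](C)C3=O)C1(C)C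
F3 | step 13 | methyl (3S)-3-[(2R,3S)-8-{[(1S,3R)-2,2-dimethyl-3-(prop-1-en-2-yl)cyclobutyl]methyl}-7-(2,2-dimethylpropanoyloxy)-2,3-dimethyl-5-[(3-methylbut-2-en-1-yl)oxy]-4-oxo-3,4-dihydro-2H-chromen-6-yl]hexanoate | C=C(C)[C@H]1C[C@@H](Cc2c(OC(=O)C(C)(C)C)c([C@@H](CCC)CC(=O)OC)c(OCC=C(C)C)c3c2O[C@H](C)[C@H](C)C3=O)C1(C)C
F4 | step 13 | methyl (3S)-3-[(2R,3S,8R)-8-{[(1S,3R)-2,2-dimethyl-3-(prop-1-en-2-yl)cyclobutyl]methyl}-7-(2,2-dimethylpropanoyloxy)-2,3-dimethyl-8-(3-methylbut-2-en-1-yl)-4,5-dioxo-3,4,5,8-tetrahydro-2H-chromen-6-yl]hexanoate | C=C(C)[C@H]1C[C@@H](C[C@@]2(CC=C(C)C)C(OC(=O)C(C)(C)C)=C([C@@H](CCC)CC(=O)OC)C(=O)C3=C2O[C@H](C)[C@H](C)C3=O)C1(C)C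
F5 | step 8 | 1-tert-butyl 7-methyl (5R)-3-oxo-5-propylheptanedioate | CC(C)(C)OC(=O)CC(=O)C[C@@H](CCC)CC(=O)OC
F6 | step 8 | 1-tert-butyl 7-methyl (2E,5R)-5-propyl-3-[2-(trimethylsilyl)ethoxy]hept-2-enedioate | CC(C)(C)OC(=O)/C=C(/OCC[Si](C)(C)C)C[C@@H](CCC)CC(=O)OC
F7 | step 8 | methyl (3R,5E)-7-chloro-7-oxo-3-propyl-5-[2-(trimethylsilyl)ethoxy]hept-5-enoate | ClC(=O)/C=C(/OCC[Si](C)(C)C)C[C@@H](CCC)CC(=O)OC
F8 | step 11 | methyl (3S)-3-[3-{[(1S,3R)-2,2-dimethyl-3-(prop-1-en-2-yl)cyclobutyl]methyl}-2,4-dihydroxy-5-[(2E)-1-hydroxy-2-methylbut-2-en-1-yl]-6-[2-(trimethylsilyl)ethoxy]phenyl]hexanoate, both carbinol epimers | C=C(C)[C@H]1C[C@@H](Cc2c(O)c([C@@H](CCC)CC(=O)OC)c(OCC[Si](C)(C)C)c(C(O)/C(C)=C/C)c2O)C1(C)C
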